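**Strategy.** Everything rests on cutting the C7–C11 and C8–O bonds of the target. Its cyclohexane ring carries O6, C11 (on C7) and O8 on three adjacent carbons, cis then trans, and the lactone ring is cis-fused at C6–C7; the key step uses exactly this. A C11 radical tethered through O6 as a bromoacetal closes 5-exo onto C7 of a C7=C8 ring alkene, and the resulting C8 radical captures O2 anti to the new bond. One operation gives the oxolane ring, two bonds and the C7/C8 stereocentres. Its precursor is the verbenone-derived 6α allylic alcohol, with C5 and C10 already set, as its 2-bromo-1-ethoxypropyl acetal.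

Key step: step 7

Remark: elemane numbering is used (C10 methyl/vinyl, C5 isopropenyl, C6 lactone oxygen, C7 carrying C11, C8 acetoxy) and β is the face of the C10 methyl; compounds 10–15 are mixtures at the acetal carbon and/or C11 (one isomer drawn), and both centres are levelled in steps 9 and 10.

**Step 1**
Reactants: 1 (1S,5S)-(−)-verbenone; 2 vinylmagnesium bromide
Product: 3 (1S,4R,5R)-4,6,6-trimethyl-4-vinylbicyclo[3.1.1]heptan-2-one (vinyl anti to the CMe2 bridge)
Conditions: CuI (0.2 equiv), THF, −40 → 0 °C; then 1 M HCl
Reagents that add atoms: none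
Why: Copper-catalysed conjugate addition of the vinyl Grignard reagent should occur on the enone face away from the overhanging gem-dimethyl bridge, which sets the quaternary centre (later C10) with vinyl anti to that bridge.

**Step 2**
Reactants: 3 (1S,4R,5R)-4,6,6-trimethyl-4-vinylbicyclo[3.1.1]heptan-2-one
Product: 4 (4R,5R)-5-methyl-4-(prop-1-en-2-yl)-5-vinylcyclohex-1-en-1-yl acetate (C7=C8 enol acetate, isopropenyl trans to vinyl)
Conditions: Zn(OAc)2, BF3·OEt2, Ac2O, 0 °C → rt
Reagents that add atoms: acetic anhydride, CC(=O)OC(C)=O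
Why: Lewis-acid-mediated cyclobutane fragmentation breaks the strained bond between the α-bridgehead and the CMe2 carbon, the tertiary cation loses a proton to give the isopropenyl group and the enolate is trapped as the regiodefined enol acetate; no stereocentre is touched, so C5 and C10 keep the trans isopropenyl/vinyl relationship.

**Step 3**
Reactants: 4 (4R,5R)-5-methyl-4-(prop-1-en-2-yl)-5-vinylcyclohex-1-en-1-yl acetate
Product: 6 (4R,5R)-5-methyl-4-(prop-1-en-2-yl)-5-vinylcyclohex-2-en-1-one (C8 ketone with C6=C7), via lithium enolate 5 (not isolated)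
Conditions: MeLi (2.1 equiv), THF, 0 °C; then PhS(Cl)=NtBu (2.2 equiv), −78 °C
Reagents that add atoms: none
Why: Methyllithium cleaves the enol acetate to the C7 lithium enolate, which is sulfenylated at C7 by N-tert-butylbenzenesulfinimidoyl chloride and undergoes syn-elimination towards C6 at low temperature (Mukaiyama dehydrogenation); the quaternary C10 rules out unsaturation on the C9 side.

**Step 4**
Reactants: 6 (4R,5R)-5-methyl-4-(prop-1-en-2-yl)-5-vinylcyclohex-2-en-1-one
Product: 7 6α,7α-epoxy ketone, 4-methyl-5-(prop-1-en-2-yl)-4-vinyl-7-oxabicyclo[4.1.0]heptan-2-one (epoxide trans to isopropenyl)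
Conditions: 30% H2O2, NaOH (0.3 equiv), MeOH, 0 °C
Reagents that add atoms: hydrogen peroxide, OO
Why: In this Weitz–Scheffer nucleophilic epoxidation hydroperoxide should add to C6 on the face opposite the neighbouring C5 isopropenyl group and the axial C10 methyl (both β), so ring closure gives the α-epoxide and fixes the C6–O configuration.

**Step 5**
Reactants: 7 6α,7α-epoxy ketone
Product: 8 (1R,5R,6R)-5-methyl-6-(prop-1-en-2-yl)-5-vinylcyclohex-2-en-1-ol (6α-OH, C7=C8)
Conditions: N2H4·H2O (3 equiv), AcOH (cat.), MeOH, 0 °C → rt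
Reagents that add atoms: none
Why: In the Wharton transposition the epoxy hydrazone opens to an allylic diazene that loses N2, leaving the C7=C8 alkene and the C6 alcohol; the C6–O bond is never broken, so the 6α configuration is retained.

**Step 6**
Reactants: 8 (1R,5R,6R)-5-methyl-6-(prop-1-en-2-yl)-5-vinylcyclohex-2-en-1-ol; 9 ethyl 1-propenyl ether (E/Z mixture)
Product: 10 6α-O-(2-bromo-1-ethoxypropyl) acetal of 8 (diastereomers at the acetal and CHBr carbons)
Conditions: 9 (3 equiv), NBS (1.2 equiv), CH2Cl2, −40 → 0 °C
Reagents that add atoms: N-bromosuccinimide, O=C1CCC(=O)N1Br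
Why: In this haloacetalisation the electron-rich enol ether, used in excess, is brominated far faster than the three unactivated alkenes and the bromo-oxocarbenium ion is captured by the C6 hydroxyl; the two new centres form unselectively, which is harmless because both are erased later.

**Step 7**
Reactants: 10 6α-O-(2-bromo-1-ethoxypropyl) acetal
Product: 12 8β-hydroxy cis-fused bicyclic ethyl acetal, via hydroperoxide 11 (not isolated)
Conditions: Bu3SnH (2.5 equiv, syringe pump), Et3B (0.2 equiv), dry air (slow stream), toluene (0.01 M), rt; then PPh3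
Reagents that add atoms: dioxygen, O=O
Why: The stannyl radical abstracts bromine from 10, the C11 radical adds through the acetal tether to C7 of the ring alkene in a 5-exo-trig closure that forms C7–C11 and the oxolane, and the secondary C8 radical is captured by O2 to give, after hydrogen transfer from the stannane, hydroperoxide 11, which PPh3 reduces to 12. The closest known reaction type is the Ueno–Stork haloacetal cyclisation run as an aerobic tin hydride process with oxygen trapping of the cyclised radical. Because the tether hangs from the 6α oxygen, C11 can only reach the α face of C7, which fixes the cis ring fusion; C11 itself forms as a mixture and is levelled later. At C8 capture is expected anti to the new axial C7–C11 bond, on the β (convex) face, giving the trans-diaxial O8/C11 arrangement, and the small size of O2 should limit the penalty from the syn-axial C10 methyl. The step needs the ring alkene to beat the isopropenyl and vinyl groups, secured because only C7 lies within 5-exo reach (the others would need 7-membered closures), and it needs cyclisation before oxygen capture of the C11 radical, secured by the fast closure of a 3-oxa-5-hexenyl radical and a low dissolved O2 concentration. The neutral conditions leave the β-alkoxy relationship around C6–C8 untouched.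

**Step 8**
Reactants: 12 8β-hydroxy cis-fused bicyclic ethyl acetal
Product: 13 8β-O-tert-butyldimethylsilyl ether of 12
Conditions: TBSOTf (1.3 equiv), 2,6-lutidine, CH2Cl2, −78 °C
Reagents that add atoms: tert-butyldimethylsilyl triflate, CC(C)(C)[Si](C)(C)OS(=O)(=O)C(F)(F)F
Why: Silylation with the silyl triflate suits the hindered axial 8β-hydroxyl and at −78 °C should be much faster than any activation of the mixed acetal; no stereocentre changes.

**Step 9**
Reactants: 13 8β-O-TBS bicyclic ethyl acetal
Product: 15 8β-(tert-butyldimethylsilyloxy) cis-fused 6α,12-lactone (C11 epimers), via lactol 14 (not isolated)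
Conditions: CrO3, H2SO4, H2O (Jones reagent), acetone, 0 °C, short reaction time
Reagents that add atoms: water, O
Why: In this Jones oxidation of a cyclic mixed acetal the aqueous acid hydrolyses the ethyl acetal to the lactol, which chromic acid oxidises to the γ-lactone, erasing the acetal centre; the secondary TBS ether and the alkenes should tolerate the brief cold exposure.

**Step 10**
Reactants: 15 8β-silyloxy cis-fused lactone
Product: 17 11-hydroxy lactone with OH on the convex face (11S), via lithium enolate 16 (not isolated)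
Conditions: LDA, THF, −78 → −40 °C; then 2-(phenylsulfonyl)-3-phenyloxaziridine, −78 °C; AcOH
Reagents that add atoms: 2-(phenylsulfonyl)-3-phenyloxaziridine, O=S(=O)(c1ccccc1)N1OC1c1ccccc1
Why: In this Davis enolate hydroxylation both C11 epimers converge on one planar enolate, which should take up oxygen on its convex face (the face of H7, away from the cyclohexane ring), placing OH exo and methyl endo as in the target; no leaving group sits β to the enolate carbon.

**Step 11**
Reactants: 17 11-hydroxy lactone; 18 angelic acid
Product: 21 11-O-angeloyl 8β-O-TBS lactone, via mixed anhydride 19 (not isolated), via lithium alkoxide 20 (not isolated)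
Conditions: 18, 2,4,6-Cl3C6H2COCl, Et3N, THF, rt, filter; 17, LiHMDS, THF, −78 °C; then the filtrate, −78 → 0 °C
Reagents that add atoms: none
Why: In this Yamaguchi-type acylation the preformed tertiary alkoxide attacks the less hindered angeloyl carbonyl of the mixed anhydride, and the absence of a nucleophilic amine catalyst together with the low temperature should suppress Z→E isomerisation to the tiglate; C11 is not affected.

**Step 12**
Reactants: 21 11-O-angeloyl 8β-O-TBS lactone
Product: 22 8β-hydroxy 11-angeloyloxy lactone
Conditions: HF·pyridine, pyridine, THF, 0 °C → rt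
Reagents that add atoms: none
Why: Fluoride-mediated desilylation under mildly acidic conditions frees O8 without generating an alkoxide, and the trans-diaxial O8/C11 arrangement keeps O8 away from both carbonyl groups, so acyl migration and translactonisation are not expected.

**Step 13**
Reactants: 22 8β-hydroxy 11-angeloyloxy lactone
Product: 23 (3S,3aR,4S,6R,7R,7aS)-4-acetoxy-6-ethenyl-3,6-dimethyl-2-oxo-7-(prop-1-en-2-yl)octahydro-1-benzofuran-3-yl (2Z)-2-methylbut-2-enoate (target)
Conditions: Ac2O, DMAP (cat.), pyridine, CH2Cl2, rt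
Reagents that add atoms: acetic anhydride, CC(=O)OC(C)=O
Why: DMAP-catalysed acylation of the secondary 8β-alcohol proceeds with retention at C8 and completes the target.

**Compound list**

1 | (1S,5S)-(−)-verbenone | CC1=CC(=O)[C@H]2C[C@@H]1C2(C)C | starting material
2 | vinylmagnesium bromide | C=C[Mg]Br | starting material
3 | (1S,4R,5R)-4,6,6-trimethyl-4-vinylbicyclo[3.1.1]heptan-2-one, vinyl anti to the CMe2 bridge | C[C@]1(C=C)CC(=O)[C@H]2C[C@@H]1C2(C)C | intermediate
4 | (4R,5R)-5-methyl-4-(prop-1-en-2-yl)-5-vinylcyclohex-1-en-1-yl acetate | C=C[C@@]1(C)CC(OC(C)=O)=CC[C@@H]1C(=C)C | intermediate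
5 | lithium (4R,5R)-5-methyl-4-(prop-1-en-2-yl)-5-vinylcyclohex-1-en-1-olate | C=C[C@@]1(C)CC([O-])=CC[C@@H]1C(=C)C.[Li+] | intermediate (not isolated)
6 | (4R,5R)-5-methyl-4-(prop-1-en-2-yl)-5-vinylcyclohex-2-en-1-one | C=C[C@@]1(C)CC(=O)C=C[C@@H]1C(=C)C | intermediate
7 | 4-methyl-5-(prop-1-en-2-yl)-4-vinyl-7-oxabicyclo[4.1.0]heptan-2-one, 6α,7α-epoxide trans to isopropenyl | C=C[C@@]1(C)CC(=O)[C@H]2O[C@H]2[C@@H]1C(=C)C | intermediate
8 | (1R,5R,6R)-5-methyl-6-(prop-1-en-2-yl)-5-vinylcyclohex-2-en-1-ol, OH trans to isopropenyl | C=C[C@@]1(C)CC=C[C@@H](O)[C@@H]1C(=C)C | intermediate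
9 | ethyl 1-propenyl ether (E/Z mixture) | CC=COCC | starting material
10 | 6α-O-(2-bromo-1-ethoxypropyl) acetal of 8 (one of four acetal/CHBr diastereomers drawn) | C=C[C@@]1(C)CC=C[C@@H](O[C@@H](OCC)[C@H](C)Br)[C@@H]1C(=C)C | intermediate
11 | 8β-hydroperoxy cis-fused bicyclic ethyl acetal (one C11/C12 isomer drawn) | C=C[C@@]1(C)C[C@H](OO)[C@@H]2[C@@H](O[C@@H](OCC)[C@H]2C)[C@@H]1C(=C)C | intermediate (not isolated)
12 | 2-ethoxy-3,6-dimethyl-7-(prop-1-en-2-yl)-6-vinyloctahydro-1-benzofuran-4-ol, cis ring fusion, 4-OH (O8) β and trans to C3 (one C2/C3 isomer drawn) | C=C[C@@]1(C)C[C@H](O)[C@@H]2[C@@H](O[C@@H](OCC)[C@H]2C)[C@@H]1C(=C)C | intermediate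
13 | 8β-O-tert-butyldimethylsilyl ether of 12 | C=C[C@@]1(C)C[C@H](O[Si](C)(C)C(C)(C)C)[C@@H]2[C@@H](O[C@@H](OCC)[C@H]2C)[C@@H]1C(=C)C | intermediate
14 | 8β-silyloxy lactol (anomers) | C=C[C@@]1(C)C[C@H](O[Si](C)(C)C(C)(C)C)[C@@H]2[C@@H](OC(O)[C@H]2C)[C@@H]1C(=C)C | intermediate (not isolated)
15 | 4-(tert-butyldimethylsilyloxy)-3,6-dimethyl-7-(prop-1-en-2-yl)-6-vinylhexahydro-1-benzofuran-2(3H)-one, cis-fused (one C11 epimer drawn) | C=C[C@@]1(C)C[C@H](O[Si](C)(C)C(C)(C)C)[C@@H]2[C@@H](OC(=O)[C@H]2C)[C@@H]1C(=C)C | intermediate
16 | lithium enolate of 15 (C11=C12) | C=C[C@@]1(C)C[C@H](O[Si](C)(C)C(C)(C)C)[C@@H]2[C@@H](OC([O-])=C2C)[C@@H]1C(=C)C.[Li+] | intermediate (not isolated)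
17 | (3S)-3-hydroxy derivative of 15, OH on the convex face (cis to H7) | C=C[C@@]1(C)C[C@H](O[Si](C)(C)C(C)(C)C)[C@@H]2[C@@H](OC(=O)[C@@]2(C)O)[C@@H]1C(=C)C | intermediate
18 | angelic acid, (Z)-2-methylbut-2-enoic acid | C/C=C(/C)C(=O)O | starting material
19 | angelic 2,4,6-trichlorobenzoic anhydride | C/C=C(/C)C(=O)OC(=O)c1c(Cl)cc(Cl)cc1Cl | intermediate (not isolated)
20 | lithium alkoxide of 17 | C=C[C@@]1(C)C[C@H](O[Si](C)(C)C(C)(C)C)[C@@H]2[C@@H](OC(=O)[C@@]2(C)[O-])[C@@H]1C(=C)C.[Li+] | intermediate (not isolated)
21 | 11-O-angeloyl 8β-O-TBS lactone | C=C[C@@]1(C)C[C@H](O[Si](C)(C)C(C)(C)C)[C@@H]2[C@@H](OC(=O)[C@@]2(C)OC(=O)/C(C)=C\C)[C@@H]1C(=C)C | intermediate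
22 | 8β-hydroxy 11-angeloyloxy lactone | C=C[C@@]1(C)C[C@H](O)[C@@H]2[C@@H](OC(=O)[C@@]2(C)OC(=O)/C(C)=C\C)[C@@H]1C(=C)C | intermediate
23 | (3S,3aR,4S,6R,7R,7aS)-4-acetoxy-6-ethenyl-3,6-dimethyl-2-oxo-7-(prop-1-en-2-yl)octahydro-1-benzofuran-3-yl (2Z)-2-methylbut-2-enoate | C=C[C@@]1(C)C[C@H](OC(C)=O)[C@@H]2[C@@H](OC(=O)[C@@]2(C)OC(=O)/C(C)=C\C)[C@@H]1C(=C)C | target

**Totals.** Total step count: 13. Longest linear sequence: 13 steps (1 → 23).

**Steps most likely to fail**

1. Step 7. The risk is poor facial selectivity in the oxygen capture at C8, because the syn-axial C10 methyl opposes approach to the β face. Capture of the C11 radical by oxygen before ring closure is a second risk. The fallback sets out from 10 and moves the C8 stereocentre from radical trapping to carbonyl reduction. The cyclisation–oxygenation is run as before, and the alcohol mixture, then mainly the 8α-alcohol F1 (the C8 epimer of 12), is oxidised without separation with Dess–Martin periodinane (NaHCO3, CH2Cl2) to the C8 ketone F2. Reduction of F2 with L-Selectride (THF, −78 °C, cold neutral work-up to avoid β-elimination of O6) should deliver hydride to the α face. That is the face the failed trapping would have shown to be open, and the bulky hydride avoids the syn-axial methyl. The product is the 8β-alcohol 12, where the route is rejoined.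

2. Step 11. The risk is Z→E isomerisation of the angeloyl unit during acyl transfer, or sluggish acylation of the tertiary alkoxide. The fallback sets out from 17 and builds the Z double bond on the substrate. After deprotonation with LiHMDS, 17 is acylated with 2-[bis(2,2,2-trifluoroethoxy)phosphoryl]propanoyl chloride to give the phosphonopropionate ester F3. A Still–Gennari olefination of F3 with acetaldehyde (KHMDS, 18-crown-6, THF, −78 °C) should then give the Z-trisubstituted enoate, which is angelate 21, where the route is rejoined.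

3. Step 5. The risk is diversion of the diazene-derived intermediates to reduced or condensed by-products, or attack of hydrazine on the epoxide, so that little allylic alcohol forms. The fallback sets out from 7 and replaces the hydrazone pathway by a reductive elimination. NaBH4 (MeOH, 0 °C) reduces 7 to the epoxy alcohol F4 (either C8 epimer serves), and MsCl/Et3N converts it into the epoxy mesylate F5. Sodium in liquid ammonia/THF at −78 °C should then expel mesylate and open the epoxide towards C7, giving the C7=C8 alkene and the untouched 6α-hydroxyl of 8, where the route is rejoined.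

**Further compounds**

F1 | step 7 | 8α-hydroxy cis-fused bicyclic ethyl acetal (C8 epimer of 12) | C=C[C@@]1(C)C[C@@H](O)[C@@H]2[C@@H](O[C@@H](OCC)[C@H]2C)[C@@H]1C(=C)C
F2 | step 7 | C8 ketone of the cis-fused bicyclic ethyl acetal | C=C[C@@]1(C)CC(=O)[C@@H]2[C@@H](O[C@@H](OCC)[C@H]2C)[C@@H]1C(=C)C
F3 | step 11 | 11-O-{2-[bis(2,2,2-trifluoroethoxy)phosphoryl]propanoyl} 8β-O-TBS lactone | C=C[C@@]1(C)C[C@H](O[Si](C)(C)C(C)(C)C)[C@@H]2[C@@H](OC(=O)[C@@]2(C)OC(=O)C(C)P(=O)(OCC(F)(F)F)OCC(F)(F)F)[C@@H]1C(=C)C
F4 | step 5 | 6α,7α-epoxy-8-ol, 4-methyl-5-(prop-1-en-2-yl)-4-vinyl-7-oxabicyclo[4.1.0]heptan-2-ol (C8 epimers) | C=C[C@@]1(C)CC(O)[C@H]2O[C@H]2[C@@H]1C(=C)C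
F5 | step 5 | methanesulfonate of F4 | C=C[C@@]1(C)CC(OS(C)(=O)=O)[C@H]2O[C@H]2[C@@H]1C(=C)C
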